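**Plan**
- Retrosynthesis: the acetic acid arm is traced back to a silyl-protected 2-hydroxyethyl group, the side chain is cut at C9=C10 (C10–C16 come from (2E,4E)-hepta-2,4-dienal), and the 1,2-dioxolane is cut at C4–C5 and O2–C3.
- Enabling feature: in the ring O1–O2–C3–C4–C5 both carbon termini are fully substituted. O1–O2–C5 (C5 with CH3 and the long chain) is a ketone-derived peroxycarbenium unit; C4–C3 (C3 with CH3 and the two-carbon arm) is an isobutene-type 1,1-disubstituted alkene.
- Forward: 11-bromoundec-1-ene becomes a methyl ketone and then a silylperoxy ketal. This and silylated isoprenol are joined in one cationic [3+2] step that closes the only ring. The bromide is then turned into a tetrazolyl sulfone, the triene is attached by olefination, and the arm is oxidised last.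
- The ketone half carries a primary bromide as spectator: it is inert to the cation and becomes the sulfone without phosphine or hydride, both of which threaten the O–O bond.
- Stereochemistry: C3 and C5 are both set in the annulation by a chiral imidodiphosphorimidate counter-anion. Two E double bonds come with the dienal and the third from the olefination.

Key step: step 6

The enantiomer of the catalyst is chosen to deliver the (3S,5S)-dioxolane 10.

Remark: the descriptor at the arm-bearing ring carbon changes from S (compounds 10–15) to R (16, 17) only because the CIP priorities change on oxidation of the arm; the spatial arrangement is the same throughout.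

**Step 1**
Reactants: 1 11-bromoundec-1-ene
Product: 2 11-bromoundecan-2-one
Conditions: PdCl2 (10 mol %), CuCl (co-catalyst), O2 (1 atm), DMF/H2O, rt
Reagents that add atoms: water, O (source of the carbonyl oxygen); dioxygen, O=O (terminal oxidant)
Why: Tsuji–Wacker oxidation, in which PdCl2 (divalent palladium) effects Markovnikov hydroxypalladation of the terminal alkene and β-hydride elimination to the methyl ketone while CuCl/O2 re-oxidise the zerovalent palladium formed, should leave the remote primary bromide untouched.

**Step 2**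
Reactants: 2 11-bromoundecan-2-one
Product: 3 11-bromo-2,2-dimethoxyundecane
Conditions: HC(OMe)3, MeOH, p-toluenesulfonic acid (cat.), rt
Reagents that add atoms: trimethyl orthoformate, COC(OC)OC; methanol, CO
Why: acid-catalysed ketalisation of an unhindered methyl ketone, driven to completion by the orthoformate, which consumes the water released.

**Step 3**
Reactants: 3 11-bromo-2,2-dimethoxyundecane
Product: 4 11-bromo-2-hydroperoxy-2-methoxyundecane (racemic)
Conditions: H2O2 (anhydrous, in Et2O, 2 equiv), camphorsulfonic acid (cat.), 0 °C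
Reagents that add atoms: hydrogen peroxide, OO
Why: acid-catalysed perhydrolysis of a dimethyl ketal (exchange of one methoxy group through the oxocarbenium ion, hydrogen peroxide being the stronger nucleophile by the alpha effect) is a standard entry to α-methoxy hydroperoxides, and the new stereocentre may form racemic because this carbon is planarised in step 6.

**Step 4**
Reactants: 4 11-bromo-2-hydroperoxy-2-methoxyundecane
Product: 5 [(11-bromo-2-methoxyundecan-2-yl)peroxy]triethylsilane (racemic)
Conditions: Et3SiCl, imidazole, 4-(dimethylamino)pyridine (cat.), CH2Cl2, 0 °C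
Reagents that add atoms: chlorotriethylsilane, CC[Si](Cl)(CC)CC
Why: O-silylation of the acidic hydroperoxide OH under mildly basic conditions, which keep the acid-labile mixed ketal intact and are too mild for N-alkylation of imidazole by the primary bromide.

**Step 5**
Reactants: 6 3-methylbut-3-en-1-ol
Product: 7 tert-butyl[(3-methylbut-3-en-1-yl)oxy]diphenylsilane
Conditions: t-BuPh2SiCl, imidazole, CH2Cl2, rt
Reagents that add atoms: tert-butyl(chloro)diphenylsilane, CC(C)(C)[Si](Cl)(c1ccccc1)c1ccccc1
Why: routine silyl ether formation on a primary alcohol, giving a bulky and weakly basic ether that should neither bind nor be cleaved by the Lewis acid of step 6.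

**Step 6**
Reactants: 5 [(11-bromo-2-methoxyundecan-2-yl)peroxy]triethylsilane; 7 tert-butyl[(3-methylbut-3-en-1-yl)oxy]diphenylsilane
Product: 10 tert-butyl{2-[(3S,5S)-5-(9-bromononyl)-3,5-dimethyl-1,2-dioxolan-3-yl]ethoxy}diphenylsilane, via peroxycarbenium ion 8 (not isolated), via tertiary carbenium ion 9 (not isolated)
Conditions: chiral imidodiphosphorimidate acid HN[P(=NSO2CF3)(O2C20H10Ar2)]2, Ar = 3,5-(CF3)2C6H3 (5 mol %, the enantiomer that delivers 10), 7 (2 equiv), toluene, −78 °C
Reagents that add atoms: none
Why: Proposed new method: the acid (and, after the first turnover, its Et3Si form, a silylium-type Lewis acid) removes the methoxy group of 5 as Et3SiOMe and leaves peroxycarbenium ion 8 tightly paired with the confined chiral anion; the CH2 terminus of 7 then adds to C5 in a Markovnikov, Prins-type step to give tertiary carbenium ion 9, whose silylated peroxide oxygen O2 captures C3 and passes Et3Si+ back to the anion, so that the cycle is closed. The closest known reactions are the racemic SnCl4-promoted [3+2] annulation of triethylsilylperoxy ketals with 1,1-disubstituted alkenes and the enantioselective additions of alkene and enol-silane nucleophiles to oxocarbenium ions under imidodiphosphorimidate catalysis (Hosomi–Sakurai-, Mukaiyama- and Prins-type), so that only the pairing of a peroxycarbenium ion with such an anion is new. The 1,2-dioxolane closes stepwise and polar, C4–C5 first and O2–C3 second, the latter as a five-membered oxygen capture of a free tertiary cation in which both former alkene carbons become ring members. C5 (S) is set in the C–C bond formation by the face of the planar cation that the anion leaves open, and C3 (S) is set in the ring closure, where the anion pocket and the preference of the two long substituents (bromononyl on C5, silyloxyethyl on C3) for opposite ring faces should favour the trans-dimethyl ring. The step needs Markovnikov regioselectivity and cyclisation in preference to proton loss, 1,2-shift of the peroxycarbenium ion or alkene oligomerisation: the 1,1-disubstituted alkene guarantees the tertiary cation at C3, the silyl peroxide is a good internal nucleophile, the low temperature and non-basic anion suppress the side paths, and bromide and silyl ether are the only other functions present. Racemic 5 is no handicap because its stereocentre is erased on ionisation.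

**Step 7**
Reactants: 10 tert-butyl{2-[(3S,5S)-5-(9-bromononyl)-3,5-dimethyl-1,2-dioxolan-3-yl]ethoxy}diphenylsilane
Product: 11 5-({9-[(3S,5S)-5-{2-[tert-butyl(diphenyl)silyloxy]ethyl}-3,5-dimethyl-1,2-dioxolan-3-yl]nonyl}sulfanyl)-1-phenyl-1H-tetrazole
Conditions: 1-phenyl-1H-tetrazole-5-thiol, K2CO3, DMF, rt
Reagents that add atoms: 1-phenyl-1H-tetrazole-5-thiol, Sc1nnnn1-c1ccccc1
Why: SN2 thioether formation at the primary bromide by the soft, weakly basic tetrazolethiolate, which needs no phosphine and should spare the di-tertiary peroxide because it has no α-hydrogen for Kornblum–DeLaMare cleavage and is hindered toward a stabilised thiolate.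

**Step 8**
Reactants: 11 5-({9-[(3S,5S)-5-{2-[tert-butyl(diphenyl)silyloxy]ethyl}-3,5-dimethyl-1,2-dioxolan-3-yl]nonyl}sulfanyl)-1-phenyl-1H-tetrazole
Product: 12 5-({9-[(3S,5S)-5-{2-[tert-butyl(diphenyl)silyloxy]ethyl}-3,5-dimethyl-1,2-dioxolan-3-yl]nonyl}sulfonyl)-1-phenyl-1H-tetrazole
Conditions: (NH4)6Mo7O24·4H2O (10 mol %), 30% aq. H2O2, EtOH/THF, 0 °C to rt
Reagents that add atoms: hydrogen peroxide, OO
Why: molybdate-catalysed peroxide oxidation of the sulfide through the sulfoxide to the sulfone, to which the dialkyl peroxide, the silyl ether and the saturated chain are inert, no alkene being present at this stage.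

**Step 9**
Reactants: 12 5-({9-[(3S,5S)-5-{2-[tert-butyl(diphenyl)silyloxy]ethyl}-3,5-dimethyl-1,2-dioxolan-3-yl]nonyl}sulfonyl)-1-phenyl-1H-tetrazole; 13 (2E,4E)-hepta-2,4-dienal
Product: 14 tert-butyl{2-[(3S,5S)-5-[(9E,11E,13E)-hexadeca-9,11,13-trien-1-yl]-3,5-dimethyl-1,2-dioxolan-3-yl]ethoxy}diphenylsilane
Conditions: KN(SiMe3)2, DME, −60 °C; then 13, −60 °C to rt; aq. NH4Cl
Reagents that add atoms: none
Why: Julia–Kocienski olefination (addition of the α-sulfonyl carbanion to the aldehyde, Smiles rearrangement, loss of SO2 and tetrazololate), which with a phenyltetrazolyl sulfone, a potassium counter-ion, an ethereal solvent and a conjugated aldehyde should form the new C9=C10 bond with E geometry, the dienal geometry being carried over and the ring offering no acidic hydrogen.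

**Step 10**
Reactants: 14 tert-butyl{2-[(3S,5S)-5-[(9E,11E,13E)-hexadeca-9,11,13-trien-1-yl]-3,5-dimethyl-1,2-dioxolan-3-yl]ethoxy}diphenylsilane
Product: 15 2-[(3S,5S)-5-[(9E,11E,13E)-hexadeca-9,11,13-trien-1-yl]-3,5-dimethyl-1,2-dioxolan-3-yl]ethan-1-ol
Conditions: Bu4NF, AcOH, THF, 0 °C to rt
Reagents that add atoms: none
Why: fluoride-driven desilylation (formation of the strong Si–F bond), buffered with acetic acid so that the medium stays non-basic toward the peroxide and the triene.

**Step 11**
Reactants: 15 2-[(3S,5S)-5-[(9E,11E,13E)-hexadeca-9,11,13-trien-1-yl]-3,5-dimethyl-1,2-dioxolan-3-yl]ethan-1-ol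
Product: 16 2-[(3R,5S)-5-[(9E,11E,13E)-hexadeca-9,11,13-trien-1-yl]-3,5-dimethyl-1,2-dioxolan-3-yl]acetaldehyde
Conditions: Dess–Martin periodinane, NaHCO3, CH2Cl2, 0 °C
Reagents that add atoms: none
Why: Dess–Martin oxidation (ligand exchange at iodine, then intramolecular proton abstraction) stops at the aldehyde under buffered, near-neutral conditions that should touch neither the triene nor the O–O bond, and the aldehyde is carried on at once to forestall β-elimination.

**Step 12**
Reactants: 16 2-[(3R,5S)-5-[(9E,11E,13E)-hexadeca-9,11,13-trien-1-yl]-3,5-dimethyl-1,2-dioxolan-3-yl]acetaldehyde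
Product: 17 2-[(3R,5S)-5-[(9E,11E,13E)-hexadeca-9,11,13-trien-1-yl]-3,5-dimethyl-1,2-dioxolan-3-yl]acetic acid
Conditions: NaClO2, NaH2PO4, 2-methylbut-2-ene, t-BuOH/H2O, 0 °C to rt
Reagents that add atoms: sodium chlorite, [Na+].[O-]Cl=O
Why: Pinnick oxidation, in which chlorous acid adds to the aldehyde and fragments to the acid, works in a weakly acidic buffer that avoids enolisation, and the hypochlorous acid released is intercepted by the excess 2-methylbut-2-ene before it can attack the triene.

**Compound list**
1 | 11-bromoundec-1-ene | C=CCCCCCCCCCBr | starting material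
2 | 11-bromoundecan-2-one | CC(=O)CCCCCCCCCBr | intermediate
3 | 11-bromo-2,2-dimethoxyundecane | CC(OC)(OC)CCCCCCCCCBr | intermediate
4 | 11-bromo-2-hydroperoxy-2-methoxyundecane (racemic) | CC(OC)(OO)CCCCCCCCCBr | intermediate
5 | [(11-bromo-2-methoxyundecan-2-yl)peroxy]triethylsilane (racemic) | CC(OC)(OO[Si](CC)(CC)CC)CCCCCCCCCBr | intermediate
6 | 3-methylbut-3-en-1-ol | C=C(C)CCO | starting material
7 | tert-butyl[(3-methylbut-3-en-1-yl)oxy]diphenylsilane | C=C(C)CCO[Si](c1ccccc1)(c1ccccc1)C(C)(C)C | intermediate
8 | peroxycarbenium ion 11-bromo-2-[(triethylsilyl)peroxy]undecan-2-ylium, ion-paired with the catalyst anion, not isolated | CC(=[O+]O[Si](CC)(CC)CC)CCCCCCCCCBr | intermediate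
9 | tertiary carbenium ion (5S)-14-bromo-1-[tert-butyl(diphenyl)silyloxy]-3,5-dimethyl-5-[(triethylsilyl)peroxy]tetradecan-3-ylium, not isolated | BrCCCCCCCCC[C@@](OO[Si](CC)(CC)CC)(C)C[C+](C)CCO[Si](c1ccccc1)(c1ccccc1)C(C)(C)C | intermediate
10 | tert-butyl{2-[(3S,5S)-5-(9-bromononyl)-3,5-dimethyl-1,2-dioxolan-3-yl]ethoxy}diphenylsilane | BrCCCCCCCCC[C@@]1(C)C[C@](C)(CCO[Si](c2ccccc2)(c2ccccc2)C(C)(C)C)OO1 | intermediate
11 | 5-({9-[(3S,5S)-5-{2-[tert-butyl(diphenyl)silyloxy]ethyl}-3,5-dimethyl-1,2-dioxolan-3-yl]nonyl}sulfanyl)-1-phenyl-1H-tetrazole | c1ccccc1-n1nnnc1SCCCCCCCCC[C@@]1(C)C[C@](C)(CCO[Si](c2ccccc2)(c2ccccc2)C(C)(C)C)OO1 | intermediate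
12 | 5-({9-[(3S,5S)-5-{2-[tert-butyl(diphenyl)silyloxy]ethyl}-3,5-dimethyl-1,2-dioxolan-3-yl]nonyl}sulfonyl)-1-phenyl-1H-tetrazole | c1ccccc1-n1nnnc1S(=O)(=O)CCCCCCCCC[C@@]1(C)C[C@](C)(CCO[Si](c2ccccc2)(c2ccccc2)C(C)(C)C)OO1 | intermediate
13 | (2E,4E)-hepta-2,4-dienal | CC/C=C/C=C/C=O | starting material
14 | tert-butyl{2-[(3S,5S)-5-[(9E,11E,13E)-hexadeca-9,11,13-trien-1-yl]-3,5-dimethyl-1,2-dioxolan-3-yl]ethoxy}diphenylsilane | CC/C=C/C=C/C=C/CCCCCCCC[C@@]1(C)C[C@](C)(CCO[Si](c2ccccc2)(c2ccccc2)C(C)(C)C)OO1 | intermediate
15 | 2-[(3S,5S)-5-[(9E,11E,13E)-hexadeca-9,11,13-trien-1-yl]-3,5-dimethyl-1,2-dioxolan-3-yl]ethan-1-ol | CC/C=C/C=C/C=C/CCCCCCCC[C@@]1(C)C[C@](C)(CCO)OO1 | intermediate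
16 | 2-[(3R,5S)-5-[(9E,11E,13E)-hexadeca-9,11,13-trien-1-yl]-3,5-dimethyl-1,2-dioxolan-3-yl]acetaldehyde | CC/C=C/C=C/C=C/CCCCCCCC[C@@]1(C)C[C@](C)(CC=O)OO1 | intermediate
17 | 2-[(3R,5S)-5-[(9E,11E,13E)-hexadeca-9,11,13-trien-1-yl]-3,5-dimethyl-1,2-dioxolan-3-yl]acetic acid | CC/C=C/C=C/C=C/CCCCCCCC[C@@]1(C)C[C@](C)(CC(=O)O)OO1 | target

**Step count**
Total step count: 12.
Longest linear sequence: 11 steps (steps 1–4 and 6–12, from 1 to 17); step 5 is a one-step side branch.

**Steps most likely to fail**

Step 6. The counter-anion may not discriminate the two faces of the peroxycarbenium ion or the two faces of the tertiary cation well enough, since CH3 and CH2R differ little in size. Achiral silyl species may also open a racemic background path, and proton loss or a 1,2-shift may compete with ring closure. The fallback sets out from 5 and 7 and uses the known racemic annulation: SnCl4 (1 equiv), CH2Cl2, −78 °C should give the stereoisomer mixture of tert-butyl{2-[5-(9-bromononyl)-3,5-dimethyl-1,2-dioxolan-3-yl]ethoxy}diphenylsilane F1. Chromatography on silica should separate its racemic (3S,5S)/(3R,5R) trans-dimethyl diastereomer F2 from the cis pair. Preparative HPLC of F2 on a chiral stationary phase (cellulose tris(3,5-dimethylphenylcarbamate)) should then deliver 10, where the route is rejoined.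

Step 9. The sulfonyl carbanion or the amide base may attack the O–O bond, the dienal may be deprotonated at its vinylogous position, and the new double bond may form with incomplete E selectivity. The fallback sets out from 10 and reverses the polarity, so that the peroxide-bearing partner is the electrophile and meets only a stabilised phosphonate anion. Ganem oxidation of the primary bromide (Me3NO, DMSO, rt) should give 9-[(3S,5S)-5-{2-[tert-butyl(diphenyl)silyloxy]ethyl}-3,5-dimethyl-1,2-dioxolan-3-yl]nonanal F3. Separately, commercial (2E,4E)-hepta-2,4-dien-1-ol is converted with PBr3 (Et2O, 0 °C) into (2E,4E)-1-bromohepta-2,4-diene F4 and by Arbuzov reaction with P(OEt)3 (heat) into diethyl [(2E,4E)-hepta-2,4-dien-1-yl]phosphonate F5. Horner–Wadsworth–Emmons reaction of F3 with the anion of F5 (LiN(SiMe3)2, THF, −78 °C to 0 °C) should give the E-configured triene 14, where the route is rejoined.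

Step 11. The β-peroxy aldehyde may lose the peroxide oxygen by β-elimination (ring opening) during oxidation or handling, and the triene may be degraded by the oxidants of steps 11 and 12. The fallback sets out from 12 and moves the oxidation ahead of the olefination, where no triene is present and an acidic oxidant can be used. Desilylation (Bu4NF, AcOH, THF) should give 2-[(3S,5S)-3,5-dimethyl-5-{9-[(1-phenyl-1H-tetrazol-5-yl)sulfonyl]nonyl}-1,2-dioxolan-3-yl]ethan-1-ol F6. Jones oxidation (CrO3, H2SO4, acetone, 0 °C) should take it directly to 2-[(3R,5S)-3,5-dimethyl-5-{9-[(1-phenyl-1H-tetrazol-5-yl)sulfonyl]nonyl}-1,2-dioxolan-3-yl]acetic acid F7. Julia–Kocienski olefination of F7 with 13 (KN(SiMe3)2, 2.2 equiv, DME, −60 °C to rt, then acidic work-up) should give 17, where the route is rejoined; the first equivalent of base forms the carboxylate, which resists α-deprotonation and hence β-elimination.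

**Further compounds**
F1 | step 6 | tert-butyl{2-[5-(9-bromononyl)-3,5-dimethyl-1,2-dioxolan-3-yl]ethoxy}diphenylsilane, mixture of the four stereoisomers | BrCCCCCCCCCC1(C)CC(C)(CCO[Si](c2ccccc2)(c2ccccc2)C(C)(C)C)OO1
F2 | step 6 | racemic trans-dimethyl diastereomer, (3S,5S) and (3R,5R), of tert-butyl{2-[5-(9-bromononyl)-3,5-dimethyl-1,2-dioxolan-3-yl]ethoxy}diphenylsilane | BrCCCCCCCCC[C@@]1(C)C[C@](C)(CCO[Si](c2ccccc2)(c2ccccc2)C(C)(C)C)OO1.BrCCCCCCCCC[C@]1(C)C[C@@](C)(CCO[Si](c2ccccc2)(c2ccccc2)C(C)(C)C)OO1
F3 | step 9 | 9-[(3S,5S)-5-{2-[tert-butyl(diphenyl)silyloxy]ethyl}-3,5-dimethyl-1,2-dioxolan-3-yl]nonanal | O=CCCCCCCCC[C@@]1(C)C[C@](C)(CCO[Si](c2ccccc2)(c2ccccc2)C(C)(C)C)OO1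
F4 | step 9 | (2E,4E)-1-bromohepta-2,4-diene | CC/C=C/C=C/CBr
F5 | step 9 | diethyl [(2E,4E)-hepta-2,4-dien-1-yl]phosphonate | CC/C=C/C=C/CP(=O)(OCC)OCC
F6 | step 11 | 2-[(3S,5S)-3,5-dimethyl-5-{9-[(1-phenyl-1H-tetrazol-5-yl)sulfonyl]nonyl}-1,2-dioxolan-3-yl]ethan-1-ol | c1ccccc1-n1nnnc1S(=O)(=O)CCCCCCCCC[C@@]1(C)C[C@](C)(CCO)OO1
F7 | step 11 | 2-[(3R,5S)-3,5-dimethyl-5-{9-[(1-phenyl-1H-tetrazol-5-yl)sulfonyl]nonyl}-1,2-dioxolan-3-yl]acetic acid | c1ccccc1-n1nnnc1S(=O)(=O)CCCCCCCCC[C@@]1(C)C[C@](C)(CC(=O)O)OO1
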